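How much complex with one exchanged can a flask with 1.10 equiv of incoming ligand give me, and when?

| flask | starting complex | incoming ligand | remark | time |
|---|---|---|---|---|
| green | 2 M | 0.55 equiv | run made earlier |  |
| amber | 2 M | 0.83 equiv | run made earlier |  |
| flask | 2.0 M | 1.10 equiv |  | 15 d |

| run | time / d | complex with one exchanged / % | starting complex / % |
|---|---|---|---|
| green | 1.67 | 21.7 | 77.8 |
| green | 2.50 | 26.7 | 73.4 |
| green | 4.00 | 31.3 | 67.8 |
| green | 8.00 | 32.4 | 64.5 |
| green | 12.0 | 33.4 | 65.2 |
| amber | 1.67 | 29.7 | 69.2 |
| amber | 2.50 | 37.3 | 61.6 |
| amber | 4.00 | 42.1 | 56.2 |
| amber | 8.00 | 44.6 | 52.8 |
| amber | 12.0 | 43.2 | 54.2 |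

(standard deviation of a reading: 0.5 percentage points)

- the moment within 15 d at which there is most complex with one exchanged
- the amount of complex with one exchanged, in percent of the starting complex charged, at that time
- the first time at which complex with one exchanged reaches 15%, in the same percent

- the analysis behind the earlier runs scatters by 0.5 percentage points, standard deviation
- steps that have been proposed: incoming ligand -> decomposed reagent; complex with one exchanged + incoming ligand <-> leaving ligand + complex with two exchanged; starting complex + incoming ligand <-> leaving ligand + complex with one exchanged

I count half-lives, and two times are enough for that. The first is the half-life of starting complex as the first reading shows it: 4.61 d in the green run and 3.14 d in the amber run. Within the scatter, it shrinks in step with the charge of incoming ligand.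

The second time comes from the last readings, where starting complex has passed 0.617 half-lives in the green run and 0.884 in the amber run. Multiplying each count by its half-life gives 2.85 d and 2.78 d, which barely differ. I call their mean, 2.81 d, the working span: the time that, at the pace of the first reading, takes starting complex down to its last reading.

For the new flask the half-life scales to 2.34 d, so the span holds 1.20 half-lives and leaves 43.5% of starting complex. In the amber run, 94.3% of what left starting complex reads as complex with one exchanged at the last reading, so for this flask I expect complex with one exchanged at about 53.3% of the starting complex charged.

The forecast gives 52.5% of complex with one exchanged at 9.5 d and the asked level at 0.39 d, adding “the peak is flat and its time is poorly defined”.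

The flask gives 51.1% of complex with one exchanged at 6.29 d and reaches the asked level at 0.437 d.

    incoming ligand → decomposed reagent (k = 0.00256 h⁻¹)
    complex with one exchanged + incoming ligand ⇌ leaving ligand + complex with two exchanged (K = 0.270, k = 0.00107 M⁻¹ h⁻¹)
    starting complex + incoming ligand ⇌ leaving ligand + complex with one exchanged (K = 2.42, k = 0.00784 M⁻¹ h⁻¹)

In the flask, at 1.50 d starting complex stood at 63.5%, with 58.7% of the incoming ligand charge still there. At 7.50 d starting complex was down to 44.5%, against my 43.5%. Decomposition of incoming ligand ran on: at 15.0 d the flask held 0.657 M of decomposed reagent and 18.3% of the incoming ligand charge, and starting complex had come back to 48.0%. For a flask like this one but with 0.660 equiv of incoming ligand, the same span gives 60.7% of starting complex left, and at 15.0 d that flask holds 61.2%.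

(The runs were computed for substances that don't exist; scatter was added.)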